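## The problem

The target, 23, is a trans-fused hydroazulene: a cyclopentane (C1–C5) shares the C1–C5 bond with a cycloheptene (C1, C5–C10) that holds a trisubstituted C8=C9 alkene. Locants used throughout: C1 is the quaternary fusion carbon (CH3), C2 and C3 the ring CH2 groups, C4 the tertiary carbinol with the isopropyl group, C5 the fusion CH, C6 the CH carrying the 4-hydroxybenzoate, C7 a CH2, C8 the methyl-bearing alkene carbon, C9 the alkene CH and C10 the CH carrying the angelate; "daucane" is used below as shorthand for this skeleton. Five stereocentres (1S,4R,5S,6S,10S) sit on the contiguous array C10–C1–C5(–C4)–C6, and one of them is an all-carbon quaternary centre that no neighbour can set, so it needs absolute control. Once C1 is fixed it can pass its information on: the bulk at C1 places the C5 substituent trans to C10, the C5 side chain steers a nucleophile to one face of a C4 carbonyl, a closed aldol transition state relates C6 to C5, and the axial C1 methyl group shields one face of a C10 carbonyl. Three oxygens must end up different (free tertiary C4–OH, aroyl ester at C6, angelate at C10), so the two secondary oxygens have to be told apart without a long protecting-group sequence. The angelate isomerises from Z to E under nucleophilic or basic acylation conditions and is an allylic ester, the tertiary alcohol dehydrates in strong acid, the phenol must be free at the end, and every intermediate with an oxygen β to a carbonyl can undergo retro-aldol cleavage or β-elimination. The enabling feature is that C1 (quaternary, with its CH3), C5 and C6 are contiguous while C4 can be a carbonyl: C4, C5, C1 with its methyl, C2 and C3 are the five carbons of 3-methylcyclopent-2-en-1-one, which can take a C10 nucleophile at C1 and a C6 aldehyde at C5 in one trans-selective operation.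

## Retrosynthesis

C10–O acyl bond and phenol protection. Target 23 is traced to its phenol silyl ether 22, and 22 is cut at the C10–O acyl bond into allylic alcohol 19 and angelic acid 20 (activated as mixed anhydride 21). The angelate is the most fragile group, so it enters in the penultimate step and afterwards sees only a near-neutral desilylation; cutting the aroyl ester last instead would expose it to further acylation and deprotection events. The forward step must esterify a hindered allylic alcohol next to a quaternary carbon without a nucleophilic catalyst.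

C10 carbinol and C6–O acyl bond. Alcohol 19 comes from enone 18 by 1,2-reduction, and 18 is cut at the C6–O acyl bond into hydroxy enone 14 and the protected acid 17 (from 4-hydroxybenzoic acid 15 through silyl ester 16). Keeping C10 as a ketone while C6 is acylated distinguishes the two secondary oxygens by oxidation state, which a diol precursor could not do; the hindered tertiary C4–OH needs no protection. The reduction must deliver hydride anti to the C1 methyl group.

C8=C9 (seven-membered ring). Hydroxy enone 14 arises from silyl ether 13. The enone of 13 is the retron of an aldol condensation: dehydration of ketol 12, which is opened at C8–C9 to diketone 11. This cut is preferred to C9–C10 or C6–C7 because it leaves a cyclopentane whose two arms on C1 and C5 are exactly what a conjugate addition–aldol sequence delivers, and because C10 keeps its oxygen. The precursor is monocyclic. The forward reaction must make C9 the nucleophile and C8 the electrophile while the C8 ketone, which has a silyloxy group β to it, is not enolised toward C7. A one-pot alkoxide condensation would lose the C6 oxygen by β-elimination, so the closure is split into two operations. The first is a low-temperature lithium aldol addition (11 to 12), in which the C4 alkoxide holds C8 as a hemiketal until the C9 enolate exists. The second is an acid dehydration (12 to 13) at a stage where C8 is no longer a carbonyl.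

Unmasking of the two ketones. Diketone 11 is traced through epoxysilane 10 to vinylsilane 9: the C10 acetyl group is the hydrolysis product of an α,β-epoxysilane, hence of the 1-silylvinyl group, and the C8 ketone is a dioxolane. No skeletal bond is cut, but both carbonyls stay hidden during the organometallic step before, and one acid treatment reveals both.

C4–isopropyl bond. Carbinol 9 is cut at the bond between C4 and the isopropyl carbon to give ketone 8. Doing this on the monocycle, before any other carbonyl exists, removes all chemoselectivity questions, and the C5 side chain together with the C1 methyl group directs the nucleophile to the face that gives 4R. A non-basic isopropyl nucleophile is required because the ketone is hindered, enolisable and β-silyloxylated.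

C1–C10 and C5–C6 (key disconnection). Ketone 8 is the silyl ether of aldol 7, which is cut at C5–C6 (aldol) and at C1–C10 (conjugate addition) into 3-methylcyclopent-2-en-1-one 5, vinylalane 2 and aldehyde 4, by way of aluminium enolate 6. Both cuts fall on the same enolate, so one flask joins three components, sets C1 by catalyst control and C5 and C6 by substrate control, and leaves C4 as the ketone needed next. The precursors are achiral and have four to seven carbons. The forward reaction must create a quaternary centre enantioselectively and trap a hindered enolate with an enolisable aldehyde in anti fashion.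

Building blocks. Vinylalane 2 is the hydroalumination product of (trimethylsilyl)acetylene 1. Aldehyde 4 is the partial reduction product of ester 3. Compounds 1, 3, 5, 15 and 20 are commercial.

## Roads not taken

Alternative 1: The cut runs through C1–C5 and C6–C7, dissolving both rings at once and leading to the acyclic yne–vinylcyclopropane A2. Forward, [Rh(CO)2Cl]2 (monovalent rhodium) would join the vinylcyclopropane and the silyl alkyne of A2 in an intramolecular [5+2] cycloaddition to give the hydroazulene diene A1.
- Merits: two rings and two bonds form in one catalytic, redox-neutral step, and the C4 carbinol is in place before cyclisation.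
- Weak points: the alkene carbon that becomes C1 is fully substituted, so the cycloaddition has to build a quaternary centre, the least favourable case for this reaction class. C1 would be controlled only by the remote C4 centre across a three-atom tether. A1 has no oxygen at C6 or C10, no methyl group at C8 and an sp2 C5, so the trans ring fusion, two carbinol centres, a methyl group and an alkene shift all remain. The enantiopure tertiary propargylic carbinol of A2 is itself a demanding target.
- Comparison: ring economy is better than in the chosen plan, which needs a separate seven-membered closure with its own regiochemical hazard. Against this, the chosen plan sets C1, C5 and C6 in one step with the C6 oxygen installed and the C10 oxygen latent, so far fewer redox and stereochemical corrections follow.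

Alternative 2: The cut removes C4–C5 and C1–C2 as two bonds of a cyclobutane, giving cycloheptenone A4 and allene A5. Forward, irradiation near 350 nm would add A5 to the enone of A4 anti to the C10 silyloxy group to give the methylenecyclobutane A3, whose four-membered ring is then expanded to the cyclopentane.
- Merits: the seven-membered ring exists from the start, so no medium-ring closure is needed, and the C10 oxygen is present early and controls the quaternary C1. In these two respects this road is better than the chosen one.
- Weak points: enone–allene photocycloadditions on cycloheptenones give strained trans-fused adducts whose C5 centre lies α to the ketone and can epimerise, and head-to-head versus head-to-tail orientation is not secured. The ring expansion must choose the right migrating bond. C6 is a ketone that still needs a stereoselective reduction. The C8 methyl group, the C8=C9 alkene and the whole C4 carbinol with its isopropyl group are still missing. A4 must first be made as a single enantiomer.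
- Comparison: the chosen plan has to set its seven-membered aldol closure against this road's preformed ring, and it does so with a closure in which only one ring size is geometrically possible. In return it delivers C1, C5 and C6 with their final substitution in one step and needs no photochemistry or ring expansion.

Alternative 3: The cut is at C9–C10 and C6–C7 and leads to dialdehyde A7 and the bis-silane A8. Forward, BF3·OEt2 would promote two successive allylsilane additions of A8 to the C10 and C6 aldehydes of A7, closing the seven-membered ring as the 8-methylene diol A6.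
- Merits: the ring closes under mild Lewis acid without enolate chemistry, the C8 carbon arrives with an alkene that can be moved to C8=C9, and both ring oxygens arrive together. As a ring-forming step it is more convergent and milder than the aldol closure chosen here.
- Weak points: neither carbinol centre is controlled, so both would be oxidised, and the resulting diketone has two similar carbonyls that must then be reduced with different facial selectivities and esterified differently. Isomerisation of the exocyclic alkene could run toward C7 as well as toward C9. A7, with a quaternary centre, an epimerisable C5 and a protected tertiary carbinol, needs its own multistep enantioselective synthesis.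
- Comparison: the chosen plan gives up the mild double allylation but keeps the two secondary oxygens distinct from the moment they are made (C6 as the aldol hydroxyl, C10 hidden in the vinylsilane). It also builds the cyclopentane stereotriad in the same step that the alternative presupposes.

Key step: step 3

## Remarks on the chemistry

- L* is the chiral sulfonate-bearing carbene 1-(2,6-diethylphenyl)-4,5-diphenyl-3-(2-sulfonatophenyl)imidazolidin-2-ylidene, used as its monovalent silver complex [Ag(L*)]2 and transferred to copper in the flask.
- Assumption: the antipode of L* that gives (S)-configured C1 is used; both antipodes derive from commercial 1,2-diphenylethane-1,2-diamine.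
- Assumption: diketone 11 is drawn open-chain although it may rest as the six-membered hemiketal between the C4 hydroxyl and the C8 ketone.

## Route

Step 1
Reactants: 1 (trimethylsilyl)acetylene
Product: 2 [1-(trimethylsilyl)vinyl]diisobutylaluminium
Conditions: (i-Bu)2AlH, hexanes, 55 °C; used as solution
Reagents that add atoms: diisobutylaluminium hydride, CC(C)C[AlH]CC(C)C
Why: Hydroalumination of a terminal silylalkyne; aluminium adds to the silicon-bearing carbon, a known regiochemical preference, so the geminal Al/Si vinyl reagent forms directly.

Step 2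
Reactants: 3 ethyl (2-methyl-1,3-dioxolan-2-yl)acetate
Product: 4 2-(2-methyl-1,3-dioxolan-2-yl)acetaldehyde
Conditions: (i-Bu)2AlH, CH2Cl2, −78 °C; aq. KNaC4H4O6
Reagents that add atoms: none
Why: Partial reduction of an ester to the aldehyde through the aluminium hemiacetal that is stable at low temperature; the ketal is inert and the aldehyde is used promptly.

Step 3
Reactants: 5 3-methylcyclopent-2-en-1-one; 2 [1-(trimethylsilyl)vinyl]diisobutylaluminium; 4 2-(2-methyl-1,3-dioxolan-2-yl)acetaldehyde
Product: 7 (2S,3S)-2-[(1S)-1-hydroxy-2-(2-methyl-1,3-dioxolan-2-yl)ethyl]-3-methyl-3-[1-(trimethylsilyl)ethenyl]cyclopentan-1-one, via aluminium enolate 6 (not isolated)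
Conditions: CuCl2·2H2O (5 mol%), [Ag(L*)]2 (2.5 mol%), THF, −78 °C; then 4, −78 → −40 °C; aq. NH4Cl
Reagents that add atoms: none
Why: Carbene transfer from silver to copper and reduction of the divalent copper salt by the alane give a chiral carbene-bound vinylcopper (monovalent copper), which complexes enone 5 and delivers the 1-silylvinyl group to the β-carbon C1 while aluminium takes the enolate oxygen to give 6. The closest known reaction type is the carbene–copper-catalysed enantioselective conjugate addition of silyl-substituted vinylaluminium reagents to β-substituted cyclic enones, joined to aldehyde trapping of the aluminium enolate that such additions leave. No ring is closed; two C–C bonds (C1–C10 and C5–C6) and three stereocentres are formed. C1 is set by the chiral carbene on copper, which selects one enantiotopic face of the enone. C5 is set by the substrate: the aldehyde approaches the enolate face anti to the bulky 1-silylvinyl group and syn to the smaller methyl group, so C6 ends up trans to C10. C6 is set by the closed chair (Zimmerman–Traxler) transition state in which aluminium bridges enolate and aldehyde oxygen; the ring-locked E enolate with the aldehyde substituent equatorial gives the anti (5S,6S) aldol. The step needs vinyl over isobutyl transfer, 1,4- over 1,2-addition and C–C bond formation faster than proton transfer from the enolisable aldehyde; the sp2 group on aluminium transfers preferentially, copper enforces conjugate addition, and the low temperature with a cold quench keeps the aldolate from retro-aldol cleavage.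

Step 4
Reactants: 7 (2S,3S)-2-[(1S)-1-hydroxy-2-(2-methyl-1,3-dioxolan-2-yl)ethyl]-3-methyl-3-[1-(trimethylsilyl)ethenyl]cyclopentan-1-one
Product: 8 (2S,3S)-2-[(1S)-1-[(tert-butyldimethylsilyl)oxy]-2-(2-methyl-1,3-dioxolan-2-yl)ethyl]-3-methyl-3-[1-(trimethylsilyl)ethenyl]cyclopentan-1-one
Conditions: TBSOTf, 2,6-lutidine, CH2Cl2, −78 °C
Reagents that add atoms: tert-butyldimethylsilyl trifluoromethanesulfonate, CC(C)(C)[Si](C)(C)OS(=O)(=O)C(F)(F)F
Why: Silylation of the aldol hydroxyl under cold, weakly basic conditions blocks retro-aldol cleavage and β-elimination before the organometallic step; no stereocentre is touched and the dioxolane tolerates the short exposure at −78 °C.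

Step 5
Reactants: 8 (2S,3S)-2-[(1S)-1-[(tert-butyldimethylsilyl)oxy]-2-(2-methyl-1,3-dioxolan-2-yl)ethyl]-3-methyl-3-[1-(trimethylsilyl)ethenyl]cyclopentan-1-one
Product: 9 (1R,2S,3S)-2-[(1S)-1-[(tert-butyldimethylsilyl)oxy]-2-(2-methyl-1,3-dioxolan-2-yl)ethyl]-3-methyl-1-(propan-2-yl)-3-[1-(trimethylsilyl)ethenyl]cyclopentan-1-ol
Conditions: i-PrMgCl, CeCl3, THF, −78 → 0 °C
Reagents that add atoms: isopropylmagnesium chloride, CC(C)[Mg]Cl
Why: Organocerium addition (isopropylcerium dichloride formed in the flask) to a hindered, enolisable ketone, the known remedy against enolisation and β-hydride reduction. The nucleophile attacks C4 on the face anti to the C5 side chain and to the pseudo-axial C1 methyl group, placing isopropyl cis to H5 and the hydroxyl cis to C6 (4R).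

Step 6
Reactants: 9 (1R,2S,3S)-2-[(1S)-1-[(tert-butyldimethylsilyl)oxy]-2-(2-methyl-1,3-dioxolan-2-yl)ethyl]-3-methyl-1-(propan-2-yl)-3-[1-(trimethylsilyl)ethenyl]cyclopentan-1-ol
Product: 10 (1R,2S,3S)-2-[(1S)-1-[(tert-butyldimethylsilyl)oxy]-2-(2-methyl-1,3-dioxolan-2-yl)ethyl]-3-methyl-1-(propan-2-yl)-3-[2-(trimethylsilyl)oxiran-2-yl]cyclopentan-1-ol (both oxirane epimers)
Conditions: mCPBA, NaHCO3, CH2Cl2, 0 °C → rt
Reagents that add atoms: 3-chloroperoxybenzoic acid, OOC(=O)c1cccc(Cl)c1
Why: Prilezhaev epoxidation of the only alkene gives the α,β-epoxysilane; the buffer protects ketal and epoxide, and the new oxirane centre is lost in the next step.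

Step 7
Reactants: 10 (1R,2S,3S)-2-[(1S)-1-[(tert-butyldimethylsilyl)oxy]-2-(2-methyl-1,3-dioxolan-2-yl)ethyl]-3-methyl-1-(propan-2-yl)-3-[2-(trimethylsilyl)oxiran-2-yl]cyclopentan-1-ol (both oxirane epimers)
Product: 11 1-[(1S,2S,3R)-2-[(1S)-1-[(tert-butyldimethylsilyl)oxy]-3-oxobutyl]-3-hydroxy-1-methyl-3-(propan-2-yl)cyclopentyl]ethan-1-one
Conditions: HClO4 (aq. 1 M), THF, 0 °C → rt
Reagents that add atoms: water, O
Why: Acid-promoted opening of the α,β-epoxysilane by water at the silicon-bearing carbon and Peterson elimination of the β-hydroxysilane give the enol of the C10 methyl ketone, a conversion known for 1-silylvinyl groups on quaternary carbon; the same medium hydrolyses the dioxolane to the C8 ketone. The trans arrangement of the C10 arm to both the C6 oxygen and the C4 hydroxyl keeps neighbouring oxygens from opening the epoxide, and cold dilute acid spares the silyl ether and the tertiary alcohol.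

Step 8
Reactants: 11 1-[(1S,2S,3R)-2-[(1S)-1-[(tert-butyldimethylsilyl)oxy]-3-oxobutyl]-3-hydroxy-1-methyl-3-(propan-2-yl)cyclopentyl]ethan-1-one
Product: 12 (1S,4R,5S,6S)-6-[(tert-butyldimethylsilyl)oxy]-4,8-dihydroxydaucan-10-one (both C8 epimers)
Conditions: LiN(SiMe3)2 (1.05 equiv), THF, −78 → 0 °C; LiN(i-Pr)2 (1.1 equiv), −78 → −20 °C; AcOH, −78 °C
Reagents that add atoms: none
Why: Intramolecular aldol addition under kinetic lithium amide conditions: the first base makes the C4 alkoxide, which is expected to close onto the C8 ketone as a six-membered hemiketal, so the second base finds acidic C–H only at C9 of the C10 acetyl group (C1 is quaternary). When the hemiketal opens, the C8 ketone appears next to the preformed C9 enolate; the trans arrangement of the two arms on C1 and C5 allows only the seven-membered closure. Low temperature, lithium counter-ion and the absence of a free C7 enolate suppress loss of the C6 silyloxy group; the new C8 centre is removed in the next step.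

Step 9
Reactants: 12 (1S,4R,5S,6S)-6-[(tert-butyldimethylsilyl)oxy]-4,8-dihydroxydaucan-10-one (both C8 epimers)
Product: 13 (1S,4R,5S,6S)-6-[(tert-butyldimethylsilyl)oxy]-4-hydroxydauc-8-en-10-one
Conditions: p-TsOH·H2O (10 mol%), benzene, rt
Reagents that add atoms: none
Why: Acid-catalysed dehydration of a tertiary β-hydroxy ketone through the C9 enol gives the conjugated C8=C9 enone, and any β,γ-isomer equilibrates into conjugation. C8 is no longer a carbonyl, so the C6 silyloxy group is not β to one, and the isolated C4 carbinol lacks enol assistance and should survive catalytic acid at room temperature.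

Step 10
Reactants: 13 (1S,4R,5S,6S)-6-[(tert-butyldimethylsilyl)oxy]-4-hydroxydauc-8-en-10-one
Product: 14 (1S,4R,5S,6S)-4,6-dihydroxydauc-8-en-10-one
Conditions: HF·pyridine, pyridine, THF, 0 °C → rt
Reagents that add atoms: none
Why: Fluoride cleavage of the secondary silyl ether under buffered, base-free conditions, which avoids γ-deprotonation of the enone and 1,4-elimination of the C6 oxygen.

Step 11
Reactants: 15 4-hydroxybenzoic acid
Product: 17 4-[(tert-butyldimethylsilyl)oxy]benzoic acid, via silyl ester 16 (not isolated)
Conditions: TBSCl, imidazole, DMF, rt; then K2CO3 (cat.), MeOH–H2O, rt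
Reagents that add atoms: tert-butyldimethylsilyl chloride, CC(C)(C)[Si](C)(C)Cl
Why: Bis-silylation of acid and phenol, then selective hydrolysis of the labile silyl ester, gives the phenol-protected acid; a silyl ether is chosen because it can be removed at the end without hydrogenation or base.

Step 12
Reactants: 14 (1S,4R,5S,6S)-4,6-dihydroxydauc-8-en-10-one; 17 4-[(tert-butyldimethylsilyl)oxy]benzoic acid
Product: 18 (1S,4R,5S,6S)-4-hydroxy-10-oxodauc-8-en-6-yl 4-[(tert-butyldimethylsilyl)oxy]benzoate
Conditions: EDC·HCl, DMAP, CH2Cl2, rt
Reagents that add atoms: none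
Why: Steglich esterification; the secondary C6 hydroxyl is acylated while the hindered tertiary C4 hydroxyl stays free, and C10 is still a ketone, so the two ester sites are distinguished by oxidation state.

Step 13
Reactants: 18 (1S,4R,5S,6S)-4-hydroxy-10-oxodauc-8-en-6-yl 4-[(tert-butyldimethylsilyl)oxy]benzoate
Product: 19 (1S,4R,5S,6S,10S)-4,10-dihydroxydauc-8-en-6-yl 4-[(tert-butyldimethylsilyl)oxy]benzoate
Conditions: NaBH4, CeCl3·7H2O, MeOH, −78 → −40 °C
Reagents that add atoms: none
Why: Luche reduction gives clean 1,2-reduction of the enone and leaves the aryl ester alone. Hydride reaches the C10 carbonyl from the face anti to the axial C1 methyl group, so the new hydroxyl is cis to that methyl group (10S).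

Step 14
Reactants: 19 (1S,4R,5S,6S,10S)-4,10-dihydroxydauc-8-en-6-yl 4-[(tert-butyldimethylsilyl)oxy]benzoate; 20 angelic acid [(2Z)-2-methylbut-2-enoic acid]
Product: 22 (1S,4R,5S,6S,10S)-4-hydroxy-10-{[(2Z)-2-methylbut-2-enoyl]oxy}dauc-8-en-6-yl 4-[(tert-butyldimethylsilyl)oxy]benzoate, via mixed anhydride 21 (not isolated)
Conditions: 2,4,6-Cl3C6H2COCl, Et3N, toluene, rt; then 19, 80 °C
Reagents that add atoms: 2,4,6-trichlorobenzoyl chloride, O=C(Cl)c1c(Cl)cc(Cl)cc1Cl (its acyl group is carried by intermediate 21 only)
Why: Yamaguchi esterification run without a nucleophilic catalyst: mixed anhydride 21 acylates the hindered allylic alcohol on heating, conditions known to preserve the Z geometry of angelates. The tertiary hydroxyl and the aryl silyl ether are inert.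

Step 15
Reactants: 22 (1S,4R,5S,6S,10S)-4-hydroxy-10-{[(2Z)-2-methylbut-2-enoyl]oxy}dauc-8-en-6-yl 4-[(tert-butyldimethylsilyl)oxy]benzoate
Product: 23 (1S,4R,5S,6S,10S)-4-hydroxy-10-{[(2Z)-2-methylbut-2-enoyl]oxy}dauc-8-en-6-yl 4-hydroxybenzoate (target)
Conditions: KHF2, MeOH, rt
Reagents that add atoms: none
Why: KHF2 in methanol cleaves phenolic silyl ethers selectively under near-neutral conditions, leaving both esters, the Z alkene and the allylic C–O bond untouched.

## Compound list

1 | (trimethylsilyl)acetylene | C#C[Si](C)(C)C | starting material
2 | [1-(trimethylsilyl)vinyl]diisobutylaluminium | C=C([Si](C)(C)C)[Al](CC(C)C)CC(C)C | intermediate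
3 | ethyl (2-methyl-1,3-dioxolan-2-yl)acetate | CCOC(=O)CC1(C)OCCO1 | starting material
4 | 2-(2-methyl-1,3-dioxolan-2-yl)acetaldehyde | CC1(CC=O)OCCO1 | intermediate
5 | 3-methylcyclopent-2-en-1-one | CC1=CC(=O)CC1 | starting material
6 | diisobutyl{[(3S)-3-methyl-3-[1-(trimethylsilyl)ethenyl]cyclopent-1-en-1-yl]oxy}aluminium | C=C([Si](C)(C)C)[C@@]1(C)CCC(O[Al](CC(C)C)CC(C)C)=C1 | intermediate (not isolated)
7 | (2S,3S)-2-[(1S)-1-hydroxy-2-(2-methyl-1,3-dioxolan-2-yl)ethyl]-3-methyl-3-[1-(trimethylsilyl)ethenyl]cyclopentan-1-one | C=C([Si](C)(C)C)[C@@]1(C)CCC(=O)[C@@H]1[C@@H](O)CC2(C)OCCO2 | intermediate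
8 | (2S,3S)-2-[(1S)-1-[(tert-butyldimethylsilyl)oxy]-2-(2-methyl-1,3-dioxolan-2-yl)ethyl]-3-methyl-3-[1-(trimethylsilyl)ethenyl]cyclopentan-1-one | C=C([Si](C)(C)C)[C@@]1(C)CCC(=O)[C@@H]1[C@@H](O[Si](C)(C)C(C)(C)C)CC2(C)OCCO2 | intermediate
9 | (1R,2S,3S)-2-[(1S)-1-[(tert-butyldimethylsilyl)oxy]-2-(2-methyl-1,3-dioxolan-2-yl)ethyl]-3-methyl-1-(propan-2-yl)-3-[1-(trimethylsilyl)ethenyl]cyclopentan-1-ol | C=C([Si](C)(C)C)[C@@]1(C)CC[C@@](O)(C(C)C)[C@@H]1[C@@H](O[Si](C)(C)C(C)(C)C)CC2(C)OCCO2 | intermediate
10 | (1R,2S,3S)-2-[(1S)-1-[(tert-butyldimethylsilyl)oxy]-2-(2-methyl-1,3-dioxolan-2-yl)ethyl]-3-methyl-1-(propan-2-yl)-3-[2-(trimethylsilyl)oxiran-2-yl]cyclopentan-1-ol (both oxirane epimers) | C[Si](C)(C)C1(CO1)[C@@]2(C)CC[C@@](O)(C(C)C)[C@@H]2[C@@H](O[Si](C)(C)C(C)(C)C)CC3(C)OCCO3 | intermediate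
11 | 1-[(1S,2S,3R)-2-[(1S)-1-[(tert-butyldimethylsilyl)oxy]-3-oxobutyl]-3-hydroxy-1-methyl-3-(propan-2-yl)cyclopentyl]ethan-1-one | CC(=O)[C@@]1(C)CC[C@@](O)(C(C)C)[C@@H]1[C@@H](O[Si](C)(C)C(C)(C)C)CC(C)=O | intermediate
12 | (1S,4R,5S,6S)-6-[(tert-butyldimethylsilyl)oxy]-4,8-dihydroxydaucan-10-one (both C8 epimers) | O=C1CC(C)(O)C[C@H](O[Si](C)(C)C(C)(C)C)[C@@H]2[C@]1(C)CC[C@@]2(O)C(C)C | intermediate
13 | (1S,4R,5S,6S)-6-[(tert-butyldimethylsilyl)oxy]-4-hydroxydauc-8-en-10-one | O=C1C=C(C)C[C@H](O[Si](C)(C)C(C)(C)C)[C@@H]2[C@]1(C)CC[C@@]2(O)C(C)C | intermediate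
14 | (1S,4R,5S,6S)-4,6-dihydroxydauc-8-en-10-one | O=C1C=C(C)C[C@H](O)[C@@H]2[C@]1(C)CC[C@@]2(O)C(C)C | intermediate
15 | 4-hydroxybenzoic acid | OC(=O)c1ccc(O)cc1 | starting material
16 | tert-butyldimethylsilyl 4-[(tert-butyldimethylsilyl)oxy]benzoate | CC(C)(C)[Si](C)(C)OC(=O)c1ccc(O[Si](C)(C)C(C)(C)C)cc1 | intermediate (not isolated)
17 | 4-[(tert-butyldimethylsilyl)oxy]benzoic acid | OC(=O)c1ccc(O[Si](C)(C)C(C)(C)C)cc1 | intermediate
18 | (1S,4R,5S,6S)-4-hydroxy-10-oxodauc-8-en-6-yl 4-[(tert-butyldimethylsilyl)oxy]benzoate | O=C1C=C(C)C[C@H](OC(=O)c3ccc(O[Si](C)(C)C(C)(C)C)cc3)[C@@H]2[C@]1(C)CC[C@@]2(O)C(C)C | intermediate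
19 | (1S,4R,5S,6S,10S)-4,10-dihydroxydauc-8-en-6-yl 4-[(tert-butyldimethylsilyl)oxy]benzoate | O[C@H]1C=C(C)C[C@H](OC(=O)c3ccc(O[Si](C)(C)C(C)(C)C)cc3)[C@@H]2[C@]1(C)CC[C@@]2(O)C(C)C | intermediate
20 | angelic acid [(2Z)-2-methylbut-2-enoic acid] | C/C=C(/C)C(=O)O | starting material
21 | (2Z)-2-methylbut-2-enoic 2,4,6-trichlorobenzoic anhydride | C/C=C(/C)C(=O)OC(=O)c1c(Cl)cc(Cl)cc1Cl | intermediate (not isolated)
22 | (1S,4R,5S,6S,10S)-4-hydroxy-10-{[(2Z)-2-methylbut-2-enoyl]oxy}dauc-8-en-6-yl 4-[(tert-butyldimethylsilyl)oxy]benzoate | C/C=C(/C)C(=O)O[C@H]1C=C(C)C[C@H](OC(=O)c3ccc(O[Si](C)(C)C(C)(C)C)cc3)[C@@H]2[C@]1(C)CC[C@@]2(O)C(C)C | intermediate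
23 | (1S,4R,5S,6S,10S)-4-hydroxy-10-{[(2Z)-2-methylbut-2-enoyl]oxy}dauc-8-en-6-yl 4-hydroxybenzoate | C/C=C(/C)C(=O)O[C@H]1C=C(C)C[C@H](OC(=O)c2ccc(O)cc2)[C@@H]2[C@]1(C)CC[C@@]2(O)C(C)C | target

## Step count and least certain steps

Total step count: 15. Longest linear sequence: 13 steps (steps 1, 3–10 and 12–15, from (trimethylsilyl)acetylene 1); steps 2 and 11 are side branches.

Step 3 (key step). The conjugate addition is the better-founded half. The likely failure is incomplete or unselective aldol trapping: the aluminium enolate next to the new quaternary centre is hindered and only moderately nucleophilic, so proton transfer from the enolisable aldehyde 4, erosion of the anti preference or retro-aldol cleavage during warming and quench may compete. Fallback: the enolate 6 is silylated in the flask with Et3SiOTf to give the triethylsilyl enol ether F1, which is isolated. MeLi in THF then releases the lithium enolate F2 regiospecifically, and its aldol reaction with 4 at −78 °C (closed transition state, same facial and anti preferences) returns to 7. This fallback sets out from 6 and comes back at 7.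

Step 8 (ring closure). Two processes threaten it. If the C8 ketone is not held as the hemiketal, deprotonation toward C7 can lead to β-elimination of the C6 silyloxy group. A seven-membered ketone–ketone aldol addition may also be reversible, so that the open diketone is recovered. Fallback, from 11 back to 13, with the C9 nucleophile defined before the electrophile is released:
- The unhindered C8 ketone is selectively re-ketalised (1,2-bis(trimethylsilyloxy)ethane, TMSOTf cat., −78 °C; the neopentyl C10 ketone does not react) to the keto ketal F3.
- LiN(i-Pr)2 and TMSCl convert the only remaining ketone into the C10 silyl enol ether F4, with the C4 hydroxyl silylated as well.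
- TMSOTf or TiCl4 at −78 °C ionises the dioxolane, and an intramolecular Mukaiyama aldol-type addition of the enol silane closes the ring to the β-(2-hydroxyethoxy) ketone F5 after aqueous work-up.
- DBU eliminates the β-alkoxy group to give enone 13, bypassing 12.

Step 5 (isopropyl addition). Attack could be slowed by the neighbouring quaternary centre to the point where enolisation, β-hydride reduction or attack on the wrong face competes. Fallback, from 8 back to 9: the smaller sp2 nucleophile from isopropenylmagnesium bromide and CeCl3 is added to give the isopropenyl carbinol F6. Its alkene is then reduced by hydroxyl-directed hydrogenation with [Ir(cod)(PCy3)(py)]PF6 and H2, which should spare the remote, hindered vinylsilane and gives 9.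

Step 13 (C10 reduction). The seven-membered enone is conformationally mobile, so facial selectivity may be poor and the 10-epimer may form alongside 19. Fallback, from 18 back to 19: substrate control is replaced by catalyst control in a Corey–Bakshi–Shibata reduction (B-methyl oxazaborolidine from diphenylprolinol, C18H20BNO, with BH3·SMe2, the enantiomer chosen to deliver hydride anti to the C1 methyl group). No new compound is involved.

Step 14 (angelate). Z to E isomerisation through the activated acyl species, or sluggish acylation of the neopentyl-type allylic alcohol at the temperature needed, may lower the yield of the Z ester. Fallback, from 19 back to 22: the alcohol is esterified with 2-[bis(2,2,2-trifluoroethoxy)phosphoryl]propanoic acid (DCC, DMAP) to the phosphonate ester F7, an acylation with no alkene to isomerise. A Still–Gennari olefination with acetaldehyde (KN(SiMe3)2, 18-crown-6, THF, −78 °C) then builds the Z double bond on the ester and gives 22.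

## Further compounds

F1 | step 3 | triethyl{[(3S)-3-methyl-3-[1-(trimethylsilyl)ethenyl]cyclopent-1-en-1-yl]oxy}silane | C=C([Si](C)(C)C)[C@@]1(C)CCC(O[Si](CC)(CC)CC)=C1
F2 | step 3 | lithium (3S)-3-methyl-3-[1-(trimethylsilyl)ethenyl]cyclopent-1-en-1-olate | C=C([Si](C)(C)C)[C@@]1(C)CCC(O[Li])=C1
F3 | step 8 | 1-[(1S,2S,3R)-2-[(1S)-1-[(tert-butyldimethylsilyl)oxy]-2-(2-methyl-1,3-dioxolan-2-yl)ethyl]-3-hydroxy-1-methyl-3-(propan-2-yl)cyclopentyl]ethan-1-one | CC(=O)[C@@]1(C)CC[C@@](O)(C(C)C)[C@@H]1[C@@H](O[Si](C)(C)C(C)(C)C)CC2(C)OCCO2
F4 | step 8 | tert-butyl{(1S)-2-(2-methyl-1,3-dioxolan-2-yl)-1-[(1S,2S,5R)-2-methyl-5-(propan-2-yl)-5-[(trimethylsilyl)oxy]-2-{1-[(trimethylsilyl)oxy]ethenyl}cyclopentyl]ethoxy}dimethylsilane | C=C(O[Si](C)(C)C)[C@@]1(C)CC[C@@](O[Si](C)(C)C)(C(C)C)[C@@H]1[C@@H](O[Si](C)(C)C(C)(C)C)CC2(C)OCCO2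
F5 | step 8 | (1S,4R,5S,6S)-6-[(tert-butyldimethylsilyl)oxy]-4-hydroxy-8-(2-hydroxyethoxy)daucan-10-one (both C8 epimers) | O=C1CC(C)(OCCO)C[C@H](O[Si](C)(C)C(C)(C)C)[C@@H]2[C@]1(C)CC[C@@]2(O)C(C)C
F6 | step 5 | (1S,2S,3S)-2-[(1S)-1-[(tert-butyldimethylsilyl)oxy]-2-(2-methyl-1,3-dioxolan-2-yl)ethyl]-3-methyl-1-(prop-1-en-2-yl)-3-[1-(trimethylsilyl)ethenyl]cyclopentan-1-ol | C=C([Si](C)(C)C)[C@@]1(C)CC[C@@](O)(C(C)=C)[C@@H]1[C@@H](O[Si](C)(C)C(C)(C)C)CC2(C)OCCO2
F0 | step 13 | none | none
F7 | step 14 | (1S,4R,5S,6S,10S)-10-({2-[bis(2,2,2-trifluoroethoxy)phosphoryl]propanoyl}oxy)-4-hydroxydauc-8-en-6-yl 4-[(tert-butyldimethylsilyl)oxy]benzoate | CC(C(=O)O[C@H]1C=C(C)C[C@H](OC(=O)c3ccc(O[Si](C)(C)C(C)(C)C)cc3)[C@@H]2[C@]1(C)CC[C@@]2(O)C(C)C)P(=O)(OCC(F)(F)F)OCC(F)(F)F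
A1 | alternative 1 | 1-methyl-4-(propan-2-yl)-6-(trimethylsilyl)-4-[(trimethylsilyl)oxy]bicyclo[5.3.0]deca-5,9-diene (daucane locants) | C1=CCCC([Si](C)(C)C)=C2[C@]1(C)CC[C@@]2(O[Si](C)(C)C)C(C)C
A2 | alternative 1 | 7-cyclopropyl-6-methyl-3-(propan-2-yl)-1-(trimethylsilyl)-3-[(trimethylsilyl)oxy]hept-6-en-1-yne | C[Si](C)(C)C#C[C@](O[Si](C)(C)C)(C(C)C)CCC(C)=CC1CC1
A3 | alternative 2 | 6-[(tert-butyldimethylsilyl)oxy]-7-methyl-9-methylidenebicyclo[5.2.0]nonan-2-one | C=C1C[C@]2(C)[C@@H](O[Si](C)(C)C(C)(C)C)CCCC(=O)[C@@H]12
A4 | alternative 2 | 4-[(tert-butyldimethylsilyl)oxy]-3-methylcyclohept-2-en-1-one | CC1=CC(=O)CCC[C@@H]1O[Si](C)(C)C(C)(C)C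
A5 | alternative 2 | propa-1,2-diene (allene) | C=C=C
A6 | alternative 3 | 8-methylidene hydroazulene-6,10-diol with C4 triethylsilyl ether (daucane locants; C6 and C10 configurations open) | OC1CC(=C)CC(O)[C@@H]2[C@]1(C)CC[C@@]2(O[Si](CC)(CC)CC)C(C)C
A7 | alternative 3 | 1-methyl-3-(propan-2-yl)-3-[(triethylsilyl)oxy]cyclopentane-1,2-dicarbaldehyde | O=C[C@@H]1[C@@](C)(C=O)CC[C@@]1(O[Si](CC)(CC)CC)C(C)C
A8 | alternative 3 | 2-methylidene-1,3-bis(trimethylsilyl)propane | C=C(C[Si](C)(C)C)C[Si](C)(C)C
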